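**Direct plan and its weak points**

A direct plan would join the two rings by a Claisen–Schmidt condensation. Ortho-prenylation and 4-O-methylation of 3,4-dihydroxybenzaldehyde would give 3-hydroxy-4-methoxy-5-prenylbenzaldehyde (A1). C-Prenylation of 2,4,6-trihydroxyacetophenone would give its 3-prenyl derivative (A2). Condensation of A1 with A2 in strong aqueous KOH would give the chalcone (A3), whose enone C=C would be hydrogenated last.
Its weakest steps would be:
- The C-prenylation of the free acylphloroglucinol to A2: the ambident polyphenoxide also gives O-prenyl, 3,5-diprenyl and geminal diprenyl products, so mono-C selectivity is poor.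
- The condensation of the two unprotected polyphenols to A3: both partners are polyanions, the reaction is slow and air-sensitive, and the 2'-hydroxychalcone can close to a flavanone on acidification.
- The final hydrogenation of A3: it must stop at the enone beside two prenyl alkenes, a chemoselectivity risk placed on the most valuable intermediate.

**Retrosynthetic overview of the new route**

Ring A is read as a tetraketide: C1' with its acyl group and the oxygenated carbons C2', C4', C6' map onto triacetic acid lactone (pyrone C2–C6 plus the 6-methyl carbon, which becomes C1').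
The key step builds benzene ring A last, from the non-aromatic pyrone 14, by methanolysis and Claisen closure of the C1'–C2' bond.
Before that, the C3' prenyl is set on pyrone C3 by Tsuji–Trost allylation, and the future C1'–C(=O) bond is made by acylating the pyrone 6-methyl dianion with a ring B Weinreb amide.
Ring B comes from a commercial bromocatechol aldehyde; its CH2CH2 bridge is made saturated by a metal-free reductive Knoevenagel step before any prenyl group exists.
So no free phloroglucinol is prenylated, no chalcone is formed and no late selective hydrogenation is needed.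

Key step: step 7

Remark: the target has no stereocentre and both prenyl alkenes carry two identical methyl groups, so no stereochemical element has to be controlled.

**Route**

Step 1
Reactants: 1 4-hydroxy-6-methyl-2H-pyran-2-one (triacetic acid lactone); 2 3-methylbut-2-en-1-yl acetate (prenyl acetate)
Product: 3 4-hydroxy-6-methyl-3-(3-methylbut-2-en-1-yl)-2H-pyran-2-one
Conditions: 1 (1.5 equiv), Pd(PPh3)4 (5 mol %), DBU (1.0 equiv), toluene, 80 °C, Ar
Reagents that add atoms: none
Why: Tsuji–Trost allylation: zerovalent palladium ionises 2 to the 1,1-dimethyl-π-allyl complex, and the soft pyrone anion (a vinylogous acid) attacks its unsubstituted terminus through C3; O-prenyl ethers re-ionise under the catalyst and funnel to the C-prenyl product, and the excess of 1 limits double allylation.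

Step 2
Reactants: 4 3-bromo-4,5-dihydroxybenzaldehyde
Product: 5 3-bromo-5-hydroxy-4-methoxybenzaldehyde
Conditions: MeI (1.05 equiv), Li2CO3 (1.1 equiv), DMF, 40 °C, 16 h
Reagents that add atoms: iodomethane, CI
Why: Williamson O-methylation in which the weak base ionises only the 4-OH, which is para to the formyl group and ortho to bromine and so clearly more acidic than the 5-OH; this is the established selectivity of 4-O-alkylation of 3,4-dihydroxybenzaldehydes.

Step 3
Reactants: 5 3-bromo-5-hydroxy-4-methoxybenzaldehyde; 6 2,2-dimethyl-1,3-dioxane-4,6-dione (Meldrum's acid)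
Product: 10 3-(3-bromo-5-hydroxy-4-methoxyphenyl)propanoic acid, via arylidene Meldrum's acid 7 (not isolated), via benzyl Meldrum's acid 8 (not isolated), via benzylmalonic acid 9 (not isolated)
Conditions: 6 (1.1 equiv), HCO2H/Et3N (5:2), 100 °C, 6 h; then H2O, 1 M HCl
Reagents that add atoms: none
Why: Knoevenagel condensation gives 7, formate transfers hydride to this very electrophilic alkylidene (conjugate reduction) to give 8, and ring cleavage to 9 followed by decarboxylation in the hot medium gives the acid; this known one-pot route from aryl aldehydes to 3-arylpropanoic acids uses no metal, so the aryl bromide should be untouched.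

Step 4
Reactants: 10 3-(3-bromo-5-hydroxy-4-methoxyphenyl)propanoic acid
Product: 11 3-(3-bromo-5-hydroxy-4-methoxyphenyl)-N-methoxy-N-methylpropanamide
Conditions: MeNHOMe·HCl (1.2 equiv), EDC·HCl (1.2 equiv), HOBt (0.2 equiv), Et3N (2.5 equiv), CH2Cl2, 0 °C to rt
Reagents that add atoms: N,O-dimethylhydroxylamine hydrochloride, CNOC.Cl
Why: Carbodiimide amide coupling through the HOBt active ester; the amine is far more nucleophilic than the free phenol, so no protection should be needed.

Step 5
Reactants: 11 3-(3-bromo-5-hydroxy-4-methoxyphenyl)-N-methoxy-N-methylpropanamide; 12 tributyl(3-methylbut-2-en-1-yl)stannane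
Product: 13 3-[3-hydroxy-4-methoxy-5-(3-methylbut-2-en-1-yl)phenyl]-N-methoxy-N-methylpropanamide
Conditions: 12 (1.5 equiv), Pd(PPh3)4 (5 mol %), DMF, 100 °C, 12 h, Ar
Reagents that add atoms: none
Why: Stille coupling: oxidative addition of zerovalent palladium into the C–Br bond, transfer of the prenyl group from tin, and reductive elimination at the less hindered CH2 terminus of the allyl ligand should give the linear prenyl arene; the neutral conditions tolerate the free phenol and the Weinreb amide.

Step 6
Reactants: 3 4-hydroxy-6-methyl-3-(3-methylbut-2-en-1-yl)-2H-pyran-2-one; 13 3-[3-hydroxy-4-methoxy-5-(3-methylbut-2-en-1-yl)phenyl]-N-methoxy-N-methylpropanamide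
Product: 14 4-hydroxy-6-{4-[3-hydroxy-4-methoxy-5-(3-methylbut-2-en-1-yl)phenyl]-2-oxobutyl}-3-(3-methylbut-2-en-1-yl)-2H-pyran-2-one
Conditions: 3 (1.3 equiv), LiN(i-Pr)2 (2.7 equiv), THF, −78 to −30 °C, 1 h; then 13 as its lithium phenoxide (LiN(SiMe3)2, 1.05 equiv, THF, −78 °C), −78 to 0 °C, 3 h; cold 1 M HCl to pH 3
Reagents that add atoms: none
Why: Weinreb ketone synthesis with a 4-hydroxy-6-methyl-2-pyrone dianion (a vinylogous acetoacetate dianion): the second deprotonation takes place at the 6-methyl group (C3 is blocked by prenyl), and this carbanion adds to the amide to give a chelated tetrahedral adduct that does not collapse before the quench, so the acidic product never meets the dianion; the ring B phenol travels as its lithium phenoxide.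

Step 7
Reactants: 14 4-hydroxy-6-{4-[3-hydroxy-4-methoxy-5-(3-methylbut-2-en-1-yl)phenyl]-2-oxobutyl}-3-(3-methylbut-2-en-1-yl)-2H-pyran-2-one
Product: 17 3,2',4',6'-tetrahydroxy-4-methoxy-3',5-diprenyldihydrochalcone, via triketo ester 15 (not isolated), via cyclohexanetrione tautomer 16 (not isolated)
Conditions: Mg(OMe)2 (8 equiv), MeOH, reflux, Ar, 16 h; then cold 1 M HCl to pH 4, EtOAc extraction
Reagents that add atoms: none
Why: Magnesium-bound methoxide opens the lactone of 14 at C2 to the chelated triketo ester 15, whose doubly activated C6 carbanion attacks the ester carbonyl C1 and expels methoxide (intramolecular Claisen, Dieckmann-type condensation), and the triketone 16 enolises irreversibly to the aromatic acylphloroglucinol 17. The closest known reaction type is the Mg(OMe)2-mediated recyclisation of 4-hydroxy-6-(2-oxoalkyl)-2-pyrones to acylphloroglucinols, the laboratory counterpart of the chalcone synthase cyclisation. Ring A closes in a 6-exo-trig mode (new bond C1'–C2', enolate carbon onto an ester carbonyl). No stereocentre is created, and the stereocentres of 15 and 16 vanish on aromatisation. The step needs Claisen closure (C6 onto C1) to win over aldol closure (C2 onto the C7 ketone): magnesium holds the C5/C7 diketone as a non-electrophilic chelated enolate while the ester stays open to attack, and the prenyl group on C2 makes any aldol adduct quaternary, so it cannot dehydrate to an arene and should revert. Because C2 of the chain lies between the C1 and C3 oxygens of the new ring, the prenyl group arrives at C3' without regiochemical ambiguity.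

**Compound list**

1 | 4-hydroxy-6-methyl-2H-pyran-2-one (triacetic acid lactone) | Cc1cc(O)cc(=O)o1 | starting material
2 | 3-methylbut-2-en-1-yl acetate (prenyl acetate) | CC(C)=CCOC(C)=O | starting material
3 | 4-hydroxy-6-methyl-3-(3-methylbut-2-en-1-yl)-2H-pyran-2-one | Cc1cc(O)c(CC=C(C)C)c(=O)o1 | intermediate
4 | 3-bromo-4,5-dihydroxybenzaldehyde | O=Cc1cc(O)c(O)c(Br)c1 | starting material
5 | 3-bromo-5-hydroxy-4-methoxybenzaldehyde | O=Cc1cc(O)c(OC)c(Br)c1 | intermediate
6 | 2,2-dimethyl-1,3-dioxane-4,6-dione (Meldrum's acid) | CC1(C)OC(=O)CC(=O)O1 | starting material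
7 | 5-(3-bromo-5-hydroxy-4-methoxybenzylidene)-2,2-dimethyl-1,3-dioxane-4,6-dione | CC1(C)OC(=O)C(=Cc2cc(O)c(OC)c(Br)c2)C(=O)O1 | intermediate (not isolated)
8 | 5-(3-bromo-5-hydroxy-4-methoxybenzyl)-2,2-dimethyl-1,3-dioxane-4,6-dione | CC1(C)OC(=O)C(Cc2cc(O)c(OC)c(Br)c2)C(=O)O1 | intermediate (not isolated)
9 | 2-(3-bromo-5-hydroxy-4-methoxybenzyl)propanedioic acid | OC(=O)C(Cc1cc(O)c(OC)c(Br)c1)C(O)=O | intermediate (not isolated)
10 | 3-(3-bromo-5-hydroxy-4-methoxyphenyl)propanoic acid | OC(=O)CCc1cc(O)c(OC)c(Br)c1 | intermediate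
11 | 3-(3-bromo-5-hydroxy-4-methoxyphenyl)-N-methoxy-N-methylpropanamide | CON(C)C(=O)CCc1cc(O)c(OC)c(Br)c1 | intermediate
12 | tributyl(3-methylbut-2-en-1-yl)stannane | CCCC[Sn](CCCC)(CCCC)CC=C(C)C | starting material
13 | 3-[3-hydroxy-4-methoxy-5-(3-methylbut-2-en-1-yl)phenyl]-N-methoxy-N-methylpropanamide | CON(C)C(=O)CCc1cc(O)c(OC)c(CC=C(C)C)c1 | intermediate
14 | 4-hydroxy-6-{4-[3-hydroxy-4-methoxy-5-(3-methylbut-2-en-1-yl)phenyl]-2-oxobutyl}-3-(3-methylbut-2-en-1-yl)-2H-pyran-2-one | COc1c(O)cc(CCC(=O)Cc2cc(O)c(CC=C(C)C)c(=O)o2)cc1CC=C(C)C | intermediate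
15 | methyl 9-[3-hydroxy-4-methoxy-5-(3-methylbut-2-en-1-yl)phenyl]-2-(3-methylbut-2-en-1-yl)-3,5,7-trioxononanoate (racemic, magnesium enolate in the flask) | COC(=O)C(CC=C(C)C)C(=O)CC(=O)CC(=O)CCc1cc(O)c(OC)c(CC=C(C)C)c1 | intermediate (not isolated)
16 | 2-{3-[3-hydroxy-4-methoxy-5-(3-methylbut-2-en-1-yl)phenyl]propanoyl}-4-(3-methylbut-2-en-1-yl)cyclohexane-1,3,5-trione (non-aromatic tautomer of 17, transient mixture of stereoisomers) | O=C(CCc1cc(O)c(OC)c(CC=C(C)C)c1)C1C(=O)CC(=O)C(CC=C(C)C)C1=O | intermediate (not isolated)
17 | 3,2',4',6'-tetrahydroxy-4-methoxy-3',5-diprenyldihydrochalcone | COc1c(O)cc(CCC(=O)c2c(O)cc(O)c(CC=C(C)C)c2O)cc1CC=C(C)C | target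

**Step count and risks**

Total steps: 7. Longest linear sequence: 6 (steps 2 to 7, from 4); step 1 is the one-step side branch that delivers 3.

Steps most likely to fail:

1. Step 7. The pyrone may resist ring opening, the polyketo chain may be cut by retro-Claisen methanolysis, or an aldol closure may compete with the Claisen closure; acidic work-up could also cyclise the C3' prenyl onto a neighbouring phenol. The fallback forms the aryl–carbonyl bond on a preformed ring A and sets out from 13. Phloroglucinol is converted (MOMCl, i-Pr2NEt) into 1,3,5-tris(methoxymethoxy)benzene F1. Lithiation between two MOM ethers (n-BuLi, THF, 0 °C) and alkylation (CuI, prenyl bromide) give 1,3,5-tris(methoxymethoxy)-2-(3-methylbut-2-en-1-yl)benzene F2. A second ortho-lithiation of F2 and addition to the lithium phenoxide of 13 (Weinreb ketone synthesis) give 3-[3-hydroxy-4-methoxy-5-(3-methylbut-2-en-1-yl)phenyl]-1-[2,4,6-tris(methoxymethoxy)-3-(3-methylbut-2-en-1-yl)phenyl]propan-1-one F3. Removal of the MOM groups (3 M HCl, MeOH, rt) brings the route back at 17.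

2. Step 6. Proton transfer from the α-CH2 of the amide to the dianion, or aggregation of the polylithiated partners, may stall the addition. The fallback replaces acylation by aldol addition and oxidation and sets out from 13. Reduction with i-Bu2AlH (THF, −78 °C) gives 3-[3-hydroxy-4-methoxy-5-(3-methylbut-2-en-1-yl)phenyl]propanal F4. The dianion of 3 adds to F4 at −78 °C, since aldehydes add faster than they enolise, to give racemic 4-hydroxy-6-{2-hydroxy-4-[3-hydroxy-4-methoxy-5-(3-methylbut-2-en-1-yl)phenyl]butyl}-3-(3-methylbut-2-en-1-yl)-2H-pyran-2-one F5. Dess–Martin oxidation (NaHCO3, CH2Cl2, 0 °C) returns to the route at 14.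

3. Step 5. Allylic transposition during the transfer from tin may give the 1,1-dimethylallyl isomer, and oxidative addition into the electron-rich, ortho-substituted aryl bromide may be slow. The fallback builds the trisubstituted alkene by metathesis and sets out from 11. Stille coupling with allyltributylstannane (Pd(PPh3)4, DMF, 100 °C), where no regiochemical question arises, gives 3-[3-hydroxy-4-methoxy-5-(prop-2-en-1-yl)phenyl]-N-methoxy-N-methylpropanamide F6. Cross-metathesis of F6 with 2-methylbut-2-ene (second-generation Grubbs catalyst, CH2Cl2, 40 °C) returns to the route at 13.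

**Further compounds**

F1 | step 7 | 1,3,5-tris(methoxymethoxy)benzene | COCOc1cc(OCOC)cc(OCOC)c1
F2 | step 7 | 1,3,5-tris(methoxymethoxy)-2-(3-methylbut-2-en-1-yl)benzene | COCOc1cc(OCOC)c(CC=C(C)C)c(OCOC)c1
F3 | step 7 | 3-[3-hydroxy-4-methoxy-5-(3-methylbut-2-en-1-yl)phenyl]-1-[2,4,6-tris(methoxymethoxy)-3-(3-methylbut-2-en-1-yl)phenyl]propan-1-one | COCOc1cc(OCOC)c(C(=O)CCc2cc(O)c(OC)c(CC=C(C)C)c2)c(OCOC)c1CC=C(C)C
F4 | step 6 | 3-[3-hydroxy-4-methoxy-5-(3-methylbut-2-en-1-yl)phenyl]propanal | O=CCCc1cc(O)c(OC)c(CC=C(C)C)c1
F5 | step 6 | 4-hydroxy-6-{2-hydroxy-4-[3-hydroxy-4-methoxy-5-(3-methylbut-2-en-1-yl)phenyl]butyl}-3-(3-methylbut-2-en-1-yl)-2H-pyran-2-one (racemic) | COc1c(O)cc(CCC(O)Cc2cc(O)c(CC=C(C)C)c(=O)o2)cc1CC=C(C)C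
F6 | step 5 | 3-[3-hydroxy-4-methoxy-5-(prop-2-en-1-yl)phenyl]-N-methoxy-N-methylpropanamide | CON(C)C(=O)CCc1cc(O)c(OC)c(CC=C)c1
A1 | direct plan | 3-hydroxy-4-methoxy-5-(3-methylbut-2-en-1-yl)benzaldehyde | COc1c(O)cc(C=O)cc1CC=C(C)C
A2 | direct plan | 1-[2,4,6-trihydroxy-3-(3-methylbut-2-en-1-yl)phenyl]ethanone | CC(=O)c1c(O)cc(O)c(CC=C(C)C)c1O
A3 | direct plan | (E)-3-[3-hydroxy-4-methoxy-5-(3-methylbut-2-en-1-yl)phenyl]-1-[2,4,6-trihydroxy-3-(3-methylbut-2-en-1-yl)phenyl]prop-2-en-1-one | COc1c(O)cc(/C=C/C(=O)c2c(O)cc(O)c(CC=C(C)C)c2O)cc1CC=C(C)C
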